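A small charge of Ctl, 0.0300 M in the grey run, stands in 2.50 M of Ptn, so we ask what share of that Ctl the Ptn leaves free.

| setting | grey | teal | blue | green | ochre |
|---|---|---|---|---|---|
| Sbt | 1.00 M | 0.500 M | 1.00 M | 1.00 M | 1.00 M |
| Ptn | 2.50 M | 2.00 M | 1.20 M | 2.50 M | 0.380 M |
| Ctl | 0.0300 M | 0.0300 M | 0.0300 M | 0.0450 M | 0.0300 M |
| time |  |  |  |  | 6.7 h |

- grey run (time / h: [Sbt] / M): 0.24: 0.861; 0.73: 0.694; 1.4: 0.544; 2.2: 0.458; 3.2: 0.396; 4.2: 0.359; 5.4: 0.331; 6.7: 0.322
- teal run (time / h: [Sbt] / M): 0.24: 0.449; 0.73: 0.360; 1.4: 0.290; 2.2: 0.247; 3.2: 0.206; 4.2: 0.179; 5.4: 0.173; 6.7: 0.168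
- blue run (time / h: [Sbt] / M): 0.24: 0.920; 0.73: 0.804; 1.4: 0.681; 2.2: 0.587; 3.2: 0.513; 4.2: 0.475; 5.4: 0.439; 6.7: 0.399
- green run (time / h: [Sbt] / M): 0.24: 0.803; 0.73: 0.565; 1.4: 0.407; 2.2: 0.309; 3.2: 0.236; 4.2: 0.209; 5.4: 0.180; 6.7: 0.169

(readings scatter by 0.005 M)

1. how the opening rate goes with [Ptn] round the charge of the grey run: the exponent of the rate at two percent of Sbt gone to Pdt
2. how the opening rate goes with [Sbt] round the charge of the grey run: the exponent of the rate at two percent of Sbt gone to Pdt (one fixed amount of Pdt, the same in the runs compared)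
3. the teal run starts with 0.500 M less of Sbt and of Ptn than the grey run, and with no Pdt. Compared where both hold the same amount of Sbt, once fifteen percent of what the teal run was charged with has turned into Pdt, is the teal run faster, slower or alike (within a tenth)?
4. Sbt in the ochre run at 6.7 h, as a share of the Sbt charged

- Overall: Sbt + Ptn -> Pdt, with Ctl as catalyst.
- Constant volume, constant temperature.
- A reading of a species includes what of it is bound.
- "The second partner" is Ptn.
- An order is taken over about fifteen percent of the charge, up and down.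

1. Our assumption is that Ctl binds Ptn in a fast equilibrium with association constant K, and that the bound form turns Sbt over. This is Michaelis-type saturation in Ptn: the rate goes as [Sbt][Ptn]/(1+K[Ptn]), and the order in Ptn equals the free share of Ctl, 1/(1+K[Ptn]).

2. We read K from the blue and grey runs, through g, the ratio of their ln([Sbt]/[Sbt] at the start) at one time. The Ctl charges are equal, so in this assumed rate law Ctl divides out of g and its value needn't be known well. The Sbt charge stands inside both logarithms, so it doesn't divide out of g and has to be known well. The Ptn charges enter as their ratio, 0.480, and they are given.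

3. The readings matter as well. At 0.24 h, g is 0.557, and one scatter on the blue reading moves it to 0.521, which shifts the order by 0.115. At 0.73 h, g is 0.597, and the same slip gives 0.580, a shift of 0.0452. So we take the later time, when the Sbt lost equals 12.2% of the Ptn charge in the grey run and 16.3% in the blue run.

4. Here g is larger than the Ptn ratio, and K = (g−a)/([Ptn]blue(1−g)). So K, the association constant of Ptn with Ctl as read from these two runs, is 0.243 L mol⁻¹. Our order in Ptn at the grey charge is 0.623.

5. The forecast differs from this. It gives 0.75 (0.5 to 1) for Ptn, on the ground that “Blue's early ln-slope is about 0.55–0.6 of grey's for 0.48 of the Ptn, giving order about 0.75”. For Sbt it gives 0.9 (0.65 to 1.1), for the teal run faster, and for the ochre run 74% (69% to 81%).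

6. The steps behind the readings:

    Ctl + Ptn ⇌ Ctl.Ptn, settled at all times (0.2290 L mol⁻¹)
    Ctl.Ptn + Sbt → Pdt + Ctl (65.52 L mol⁻¹ h⁻¹)
    Ctl + Ptn → J + Ptn (0.3323 L mol⁻¹ h⁻¹)
    Ctl + E → J

The flask gives orders of 0.64 in Ptn and 1.0 in Sbt, the teal run faster, and 69.5% of the Sbt left in the ochre run. The blue run makes Pdt at 0.35 M h⁻¹ where 2% of the Sbt of the grey run have turned. Carrying that rate to the teal charge with K = 0.243 L mol⁻¹ and the rate law of step 1 gives 0.257 M h⁻¹. The teal run itself stands at 0.25 M h⁻¹ at that point.

The earlier runs and the new flask were generated by integration on assumed constants.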